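**Retrosynthetic overview**
- The 14-membered ring is closed last by a C3–C4 Nozaki–Hiyama–Kishi coupling of a seco aldehyde / alkenyl iodide.
- C9–OH and C11–OAc come from one Evans–Tishchenko reduction of a β-hydroxy enone, itself made by a C10–C11 boron aldol between a lactone aldehyde and a (Z)-enone/(E)-alkenyl iodide fragment (from pent-3-yn-1-ol).
- The ε-lactone comes from Baeyer–Villiger ring expansion of a 2,2,5-trisubstituted cyclohexanone (C12–O formed with retention), followed by α-methylenation.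
- That cyclohexanone comes from o-cresol: Birch dearomatisation of its silyl ether to a regiodefined tetrasubstituted enol silane (key step), then catalytic asymmetric hydroxymethylation (C12) and Rh-catalysed asymmetric 1,4-addition (C1).
- Ring order: six-membered carbocycle (from the arene) → seven-membered lactone → fourteen-membered carbocycle.

Numbering used in the comments (cembrane numbering of the target): C1 = lactone-ring CH, C3/C9 = carbinols, C11 = CH–OAc, C12 = quaternary C–O, C15 = C(=CH2), C16 = lactone C=O; the target is 1S,3R,4E,7Z,9R,11R,12S.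

**Route**

Step 1
Reactants: 1 o-cresol (2-methylphenol)
Product: 2 tert-butyldimethyl(2-methylphenoxy)silane
Conditions: TBSCl, imidazole, DMF, rt
Reagents that add atoms: tert-butyldimethylsilyl chloride, C[Si](C)(Cl)C(C)(C)C
Why: O-silylation gives an aryl silyl ether that survives dissolving-metal reduction and already carries the silicon of the later enol silane; no stereocentre.

Step 2
Reactants: 2 tert-butyldimethyl(2-methylphenoxy)silane
Product: 3 tert-butyldimethyl[(2-methylcyclohexa-1,4-dien-1-yl)oxy]silane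
Conditions: Li, NH3(l)/THF, t-BuOH, −78 to −33 °C
Reagents that add atoms: none
Why: Birch reduction (the key dearomatisation): the O and methyl donors stay on sp2 carbons, so only the 2,5-dihydro isomer forms, a tetrasubstituted enol silane at the future C12 that cannot be made regioselectively from the ketone; no stereocentre yet.

Step 3
Reactants: 3 tert-butyldimethyl[(2-methylcyclohexa-1,4-dien-1-yl)oxy]silane
Product: 4 (6S)-6-(hydroxymethyl)-6-methylcyclohex-3-en-1-one
Conditions: 35% aq. HCHO, Sc(OTf)3 (10 mol%), (R,R)-6,6'-bis(1-hydroxy-2,2-dimethylpropyl)-2,2'-bipyridine (12 mol%), DME/H2O, −20 to 0 °C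
Reagents that add atoms: formaldehyde, C=O
Why: Kobayashi-type catalytic asymmetric Mukaiyama aldol (hydroxymethylation): the chiral Sc(OTf)3–bipyridine complex activates formaldehyde and shields one face of the prochiral enol silane, setting the C12 quaternary centre as S (the ligand antipode is used if the facial sense on this substrate is reversed).

Step 4
Reactants: 4 (6S)-6-(hydroxymethyl)-6-methylcyclohex-3-en-1-one; 5 2-[(E)-2-ethoxyethenyl]-4,4,5,5-tetramethyl-1,3,2-dioxaborolane
Product: 8 (2S,5S)-5-(2,2-diethoxyethyl)-2-(hydroxymethyl)-2-methylcyclohexan-1-one, via conjugated enone 6 (not isolated), via enol ether 7 (not isolated)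
Conditions: [Rh(cod)OH]2 (2.5 mol%), (R)-BINAP (6 mol%), Et3N (1 equiv), dioxane/H2O 10:1, 35 °C; evaporate; EtOH, PPTS (10 mol%), rt
Reagents that add atoms: ethanol, CCO
Why: Base-mediated β,γ→α,β isomerisation, then Hayashi–Miyaura Rh-catalysed asymmetric 1,4-addition in which the (R)-BINAP–Rh alkenyl species selects the enone face that sets C1 (catalyst control, the remote C12 exerting little bias), and acid-catalysed addition of ethanol to the enol ether masks the future C3 aldehyde as its diethyl acetal.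

Step 5
Reactants: 8 (2S,5S)-5-(2,2-diethoxyethyl)-2-(hydroxymethyl)-2-methylcyclohexan-1-one
Product: 9 (4S,7S)-4-(2,2-diethoxyethyl)-7-(hydroxymethyl)-7-methyloxepan-2-one
Conditions: mCPBA, NaHCO3, CH2Cl2, 0 °C to rt
Reagents that add atoms: 3-chloroperbenzoic acid, O=C(OO)c1cccc(Cl)c1
Why: Baeyer–Villiger oxidation: the fully substituted C12 migrates in preference to the C15 methylene and with retention, so the ring expands to the ε-lactone and the tertiary C12–O centre is S.

Step 6
Reactants: 9 (4S,7S)-4-(2,2-diethoxyethyl)-7-(hydroxymethyl)-7-methyloxepan-2-one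
Product: 12 (4S,7S)-4-(2,2-diethoxyethyl)-7-(hydroxymethyl)-7-methyl-3-methylideneoxepan-2-one, via Mannich base 10 (not isolated), via ammonium iodide 11 (not isolated)
Conditions: LiN(iPr)2 (2.2 equiv), THF, −78 °C; CH2=NMe2+ I− (1.1 equiv), −78 to 0 °C; crude amine: MeI, MeOH, rt; then aq. NaHCO3/CH2Cl2, rt
Reagents that add atoms: Eschenmoser's salt (N,N-dimethylmethyleneiminium iodide), C=[N+](C)C.[I-]
Why: Mannich aminomethylation of the lactone enolate (C15 is the only enolisable position), N-methylation and E1cB loss of trimethylamine install the exocyclic methylene, the transient C15 centre becoming sp2 while C1 and C12 are untouched.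

Step 7
Reactants: 12 (4S,7S)-4-(2,2-diethoxyethyl)-7-(hydroxymethyl)-7-methyl-3-methylideneoxepan-2-one
Product: 13 (2S,5S)-5-(2,2-diethoxyethyl)-2-methyl-6-methylidene-7-oxooxepane-2-carbaldehyde
Conditions: Dess–Martin periodinane, NaHCO3, CH2Cl2, 0 °C to rt
Reagents that add atoms: none
Why: Dess–Martin oxidation of the neopentyl primary alcohol gives the non-enolisable α-acyloxy aldehyde (C11) without touching the acetal or the methylene lactone; no stereocentre is formed or put at risk.

Step 8
Reactants: 14 pent-3-yn-1-ol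
Product: 16 (3E)-4-iodopent-3-en-1-ol, via alkenylzirconocene 15 (not isolated)
Conditions: Cp2Zr(H)Cl (2.5 equiv), THF, rt to 40 °C; then I2, 0 °C
Reagents that add atoms: iodine, II
Why: Hydrozirconation–iodination: syn Zr–H addition, equilibration of zirconium to the methyl-bearing alkyne carbon under excess hydride and iodinolysis with retention give the E-2-iodoalkene that becomes C4–C7 (E C4=C5).

Step 9
Reactants: 16 (3E)-4-iodopent-3-en-1-ol
Product: 17 (3E)-4-iodopent-3-enal
Conditions: Dess–Martin periodinane, NaHCO3, CH2Cl2, 0 °C; used crude at once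
Reagents that add atoms: none
Why: Buffered Dess–Martin oxidation gives the β,γ-unsaturated aldehyde without moving the double bond into conjugation.

Step 10
Reactants: 17 (3E)-4-iodopent-3-enal; 18 ethyl 2-[bis(2,2,2-trifluoroethoxy)phosphoryl]propanoate
Product: 19 ethyl (2Z,5E)-6-iodo-2-methylhepta-2,5-dienoate
Conditions: 18, KN(SiMe3)2, 18-crown-6, THF, −78 °C; then 17
Reagents that add atoms: none
Why: Still–Gennari olefination: fast, irreversible elimination from the kinetic adduct of the trifluoroethyl phosphonate gives the Z trisubstituted enoate (C7=C8 with C6 cis to C9).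

Step 11
Reactants: 19 ethyl (2Z,5E)-6-iodo-2-methylhepta-2,5-dienoate
Product: 20 (2Z,5E)-6-iodo-N-methoxy-N,2-dimethylhepta-2,5-dienamide
Conditions: MeNH(OMe)·HCl, i-PrMgCl, THF, −20 °C
Reagents that add atoms: N,O-dimethylhydroxylamine hydrochloride, CNOC.Cl
Why: Weinreb amidation by the magnesium amide leaves the Z olefin intact, and at −20 °C iodine–magnesium exchange of the alkenyl iodide is slow.

Step 12
Reactants: 20 (2Z,5E)-6-iodo-N-methoxy-N,2-dimethylhepta-2,5-dienamide
Product: 21 (3Z,6E)-7-iodo-3-methylocta-3,6-dien-2-one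
Conditions: MeMgBr, THF, −78 to 0 °C; aq. NH4Cl
Reagents that add atoms: methylmagnesium bromide, C[Mg]Br
Why: Weinreb ketone synthesis: the stable magnesium chelate stops after one addition and releases the Z methyl enone (C8–C10) on work-up.

Step 13
Reactants: 21 (3Z,6E)-7-iodo-3-methylocta-3,6-dien-2-one; 13 (2S,5S)-5-(2,2-diethoxyethyl)-2-methyl-6-methylidene-7-oxooxepane-2-carbaldehyde
Product: 23 (4S,7S)-4-(2,2-diethoxyethyl)-7-[(1R,4Z,7E)-1-hydroxy-8-iodo-4-methyl-3-oxonona-4,7-dien-1-yl]-7-methyl-3-methylideneoxepan-2-one, via boron enolate 22 (not isolated)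
Conditions: 21, (c-Hex)2BCl, Et3N, Et2O, −78 to 0 °C; then 13, −78 to −20 °C; MeOH, pH 7 buffer
Reagents that add atoms: none
Why: Boron-mediated aldol of the kinetic methyl-ketone enolate with the α-acyloxy aldehyde: without chelation the enolate attacks anti to the C12–O bond and past the methyl rather than the ring CH2 (Cornforth / polar Felkin–Anh), setting C11 as R.

Step 14
Reactants: 23 (the β-hydroxy enone of step 13)
Product: 24 (1R,3R,4Z,7E)-1-[(2S,5S)-5-(2,2-diethoxyethyl)-2-methyl-6-methylidene-7-oxooxepan-2-yl]-3-hydroxy-8-iodo-4-methylnona-4,7-dien-1-yl acetate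
Conditions: MeCHO (8 equiv), SmI2 (0.3 equiv), THF, −10 °C
Reagents that add atoms: acetaldehyde, CC=O
Why: Evans–Tishchenko reduction: the samarium-bound hemiacetal on O11 delivers hydride intramolecularly to the C9 ketone through a six-membered chair transition state, giving the 1,3-anti diol (C9 R) with the acetate on O11 and O9 free in one operation.

Step 15
Reactants: 24 (the hydroxy acetate of step 14)
Product: 25 (1R,3R,4Z,7E)-3-hydroxy-8-iodo-4-methyl-1-[(2S,5S)-2-methyl-6-methylidene-7-oxo-5-(2-oxoethyl)oxepan-2-yl]nona-4,7-dien-1-yl acetate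
Conditions: PPTS (0.2 equiv), acetone/H2O 10:1, 40 °C
Reagents that add atoms: water, O
Why: Mild acid-catalysed acetal hydrolysis releases the C3 aldehyde while the acetate, allylic alcohol, skipped diene and methylene lactone survive; no stereocentre is touched.

Step 16
Reactants: 25 (the seco aldehyde / alkenyl iodide of step 15)
Product: 26 (1S,3R,4E,7Z,9R,11R,12S)-11-acetoxy-3,9-dihydroxycembra-4,7,15(17)-trien-16,12-olide (target)
Conditions: CrCl2 (10 equiv), NiCl2 (2 mol%), (S)-N-[2-(4-isopropyl-4,5-dihydrooxazol-2-yl)-6-methylphenyl]methanesulfonamide (11 equiv), Et3N (11 equiv), THF/MeCN 1:1, 2 mM, rt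
Reagents that add atoms: none
Why: Nozaki–Hiyama–Kishi macrocyclisation: Ni-catalysed insertion into the C–I bond, transmetalation to chromium and addition to the aldehyde close the 14-membered ring with retention of the E olefin, the chiral sulfonamide on chromium (antipode chosen as needed) directing attack to the aldehyde face that gives the 3R carbinol.

**Compound list**
1 | o-cresol (2-methylphenol) | Cc1ccccc1O | starting material
2 | tert-butyldimethyl(2-methylphenoxy)silane | Cc1ccccc1O[Si](C)(C)C(C)(C)C | intermediate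
3 | tert-butyldimethyl[(2-methylcyclohexa-1,4-dien-1-yl)oxy]silane | CC1=C(O[Si](C)(C)C(C)(C)C)CC=CC1 | intermediate
4 | (6S)-6-(hydroxymethyl)-6-methylcyclohex-3-en-1-one | O=C1CC=CC[C@@]1(C)CO | intermediate
5 | 2-[(E)-2-ethoxyethenyl]-4,4,5,5-tetramethyl-1,3,2-dioxaborolane | CCO/C=C/B1OC(C)(C)C(C)(C)O1 | starting material
6 | (6S)-6-(hydroxymethyl)-6-methylcyclohex-2-en-1-one | O=C1C=CCC[C@@]1(C)CO | intermediate
7 | (2S,5R)-5-[(E)-2-ethoxyethenyl]-2-(hydroxymethyl)-2-methylcyclohexan-1-one | O=C1C[C@H](/C=C/OCC)CC[C@@]1(C)CO | intermediate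
8 | (2S,5S)-5-(2,2-diethoxyethyl)-2-(hydroxymethyl)-2-methylcyclohexan-1-one | O=C1C[C@H](CC(OCC)OCC)CC[C@@]1(C)CO | intermediate
9 | (4S,7S)-4-(2,2-diethoxyethyl)-7-(hydroxymethyl)-7-methyloxepan-2-one | C1C(=O)O[C@@](CO)(C)CC[C@H]1CC(OCC)OCC | intermediate
10 | (4S,7S)-4-(2,2-diethoxyethyl)-3-[(dimethylamino)methyl]-7-(hydroxymethyl)-7-methyloxepan-2-one (C3 epimers) | CN(C)CC1C(=O)O[C@@](CO)(C)CC[C@H]1CC(OCC)OCC | intermediate
11 | {[(4S,7S)-4-(2,2-diethoxyethyl)-7-(hydroxymethyl)-7-methyl-2-oxooxepan-3-yl]methyl}trimethylammonium iodide (C3 epimers) | C[N+](C)(C)CC1C(=O)O[C@@](CO)(C)CC[C@H]1CC(OCC)OCC.[I-] | intermediate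
12 | (4S,7S)-4-(2,2-diethoxyethyl)-7-(hydroxymethyl)-7-methyl-3-methylideneoxepan-2-one | C=C1C(=O)O[C@@](CO)(C)CC[C@H]1CC(OCC)OCC | intermediate
13 | (2S,5S)-5-(2,2-diethoxyethyl)-2-methyl-6-methylidene-7-oxooxepane-2-carbaldehyde | C=C1C(=O)O[C@@](C=O)(C)CC[C@H]1CC(OCC)OCC | intermediate
14 | pent-3-yn-1-ol | CC#CCCO | starting material
15 | (E)-alkenylzirconocene chloride from syn Zr–H addition to 14 (Zr on the methyl-bearing carbon, O bound to a second Cp2ZrCl unit) | C/C(=C\CCO[Zr](Cl)(C1C=CC=C1)C1C=CC=C1)[Zr](Cl)(C1C=CC=C1)C1C=CC=C1 | intermediate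
16 | (3E)-4-iodopent-3-en-1-ol | C/C(I)=C\CCO | intermediate
17 | (3E)-4-iodopent-3-enal | C/C(I)=C\CC=O | intermediate
18 | ethyl 2-[bis(2,2,2-trifluoroethoxy)phosphoryl]propanoate | CCOC(=O)C(C)P(=O)(OCC(F)(F)F)OCC(F)(F)F | starting material
19 | ethyl (2Z,5E)-6-iodo-2-methylhepta-2,5-dienoate | CCOC(=O)/C(C)=C\C/C=C(\C)I | intermediate
20 | (2Z,5E)-6-iodo-N-methoxy-N,2-dimethylhepta-2,5-dienamide | CON(C)C(=O)/C(C)=C\C/C=C(\C)I | intermediate
21 | (3Z,6E)-7-iodo-3-methylocta-3,6-dien-2-one | CC(=O)/C(C)=C\C/C=C(\C)I | intermediate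
22 | dicyclohexyl{[(3Z,6E)-7-iodo-3-methylocta-1,3,6-trien-2-yl]oxy}borane | C=C(OB(C1CCCCC1)C1CCCCC1)/C(C)=C\C/C=C(\C)I | intermediate
23 | (4S,7S)-4-(2,2-diethoxyethyl)-7-[(1R,4Z,7E)-1-hydroxy-8-iodo-4-methyl-3-oxonona-4,7-dien-1-yl]-7-methyl-3-methylideneoxepan-2-one | C=C1C(=O)O[C@@]([C@H](O)CC(=O)/C(C)=C\C/C=C(\C)I)(C)CC[C@H]1CC(OCC)OCC | intermediate
24 | (1R,3R,4Z,7E)-1-[(2S,5S)-5-(2,2-diethoxyethyl)-2-methyl-6-methylidene-7-oxooxepan-2-yl]-3-hydroxy-8-iodo-4-methylnona-4,7-dien-1-yl acetate | C=C1C(=O)O[C@@]([C@H](OC(C)=O)C[C@@H](O)/C(C)=C\C/C=C(\C)I)(C)CC[C@H]1CC(OCC)OCC | intermediate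
25 | (1R,3R,4Z,7E)-3-hydroxy-8-iodo-4-methyl-1-[(2S,5S)-2-methyl-6-methylidene-7-oxo-5-(2-oxoethyl)oxepan-2-yl]nona-4,7-dien-1-yl acetate | C=C1C(=O)O[C@@]([C@H](OC(C)=O)C[C@@H](O)/C(C)=C\C/C=C(\C)I)(C)CC[C@H]1CC=O | intermediate
26 | (1S,3R,4E,7Z,9R,11R,12S)-11-acetoxy-3,9-dihydroxycembra-4,7,15(17)-trien-16,12-olide (CNP0183491.2) | C=C1C(=O)O[C@@]2(C)CC[C@H]1C[C@@H](O)/C(C)=C/C/C=C(/C)[C@H](O)C[C@H]2OC(C)=O | target

**Step count and risks**
Total steps: 16. Longest linear sequence: 11 (steps 1–7, then 13–16); the iodo-enone branch is steps 8–12.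

Three steps most likely to fail:

Step 3. The Sc-catalysed hydroxymethylation is established for trimethylsilyl enolates of aryl ketones; a TBS enolate of a purely aliphatic tetrasubstituted enol may react slowly, hydrolyse instead, or give low ee. Fallback (from 3, back at 4): a kinetic resolution replaces asymmetric catalysis. Yb(OTf)3 and aqueous HCHO in THF convert 3 into racemic 6-(hydroxymethyl)-6-methylcyclohex-3-en-1-one F1. Lipase PS with vinyl acetate in t-BuOMe then acylates one enantiomer, ideally giving (R)-(1-methyl-2-oxocyclohex-4-en-1-yl)methyl acetate F2 and leaving (S)-alcohol 4. If the lipase prefers the S alcohol, its acetate is separated and cleaved with K2CO3/MeOH to give 4.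

Step 4. Three things must work in one pot: conjugation without retro-aldol loss of formaldehyde, transmetalation of an alkoxyvinyl boronate without protodeboronation, and catalyst-controlled facial selectivity. Fallback (from 4, back at 8): the two-carbon unit is added as a plain vinyl group and oxidised afterwards. K[CH2=CH–BF3] with [Rh(cod)OH]2/(R)-BINAP in dioxane/H2O gives (2S,5R)-5-ethenyl-2-(hydroxymethyl)-2-methylcyclohexan-1-one F3. Aldehyde-selective Wacker oxidation (PdCl2(PhCN)2, CuCl2, AgNO2, O2, t-BuOH/MeNO2) gives 2-[(1S,4S)-4-(hydroxymethyl)-4-methyl-3-oxocyclohexyl]acetaldehyde F4. HC(OEt)3, EtOH and PPTS then give 8.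

Step 16. Ring closure itself is well precedented, but the C3 configuration depends on whether the chiral chromium ligand can override the macrocycle's own bias. Fallback (from 25, back at 26): C3 is set by reagent-controlled reduction instead of C–C bond formation. Ligand-free CrCl2/NiCl2 in DMSO/THF closes the ring to 26 mixed with its C3 epimer, (1S,3S,4E,7Z,9R,11R,12S)-11-acetoxy-3,9-dihydroxycembra-4,7,15(17)-trien-16,12-olide F5. MnO2 in CH2Cl2 oxidises both allylic carbinols of the mixture to (1S,4E,7Z,11R,12S)-11-acetoxy-3,9-dioxocembra-4,7,15(17)-trien-16,12-olide F6. (S)-Me-CBS with BH3·SMe2 at −40 °C then reduces both ketones with the same facial sense, because each is flanked by an alkenyl (large) and a CH2 (small) group, giving the 3R,9R diol 26.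

Further compounds
F1 | step 3 | racemic 6-(hydroxymethyl)-6-methylcyclohex-3-en-1-one | O=C1CC=CCC1(C)CO
F2 | step 3 | (R)-(1-methyl-2-oxocyclohex-4-en-1-yl)methyl acetate | CC(=O)OC[C@@]1(C)CC=CCC1=O
F3 | step 4 | (2S,5R)-5-ethenyl-2-(hydroxymethyl)-2-methylcyclohexan-1-one | O=C1C[C@H](C=C)CC[C@@]1(C)CO
F4 | step 4 | 2-[(1S,4S)-4-(hydroxymethyl)-4-methyl-3-oxocyclohexyl]acetaldehyde | O=C1C[C@H](CC=O)CC[C@@]1(C)CO
F5 | step 16 | (1S,3S,4E,7Z,9R,11R,12S)-11-acetoxy-3,9-dihydroxycembra-4,7,15(17)-trien-16,12-olide (C3 epimer of 26) | C=C1C(=O)O[C@@]2(C)CC[C@H]1C[C@H](O)/C(C)=C/C/C=C(/C)[C@H](O)C[C@H]2OC(C)=O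
F6 | step 16 | (1S,4E,7Z,11R,12S)-11-acetoxy-3,9-dioxocembra-4,7,15(17)-trien-16,12-olide | C=C1C(=O)O[C@@]2(C)CC[C@H]1CC(=O)/C(C)=C/C/C=C(/C)C(=O)C[C@H]2OC(C)=O
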